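**Assumption:** nortopsentin A has no stereocentre (it is achiral), so no stereocontrol is needed; the 1H-imidazole tautomers are one compound.

## Retrosynthetic overview

1. Only the imidazole ring is built; both 6-bromoindole units are bought intact and both come from the same aldehyde 1.
2. Imidazole ⇒ aryl glyoxal 4 (C4 and C5) + aldehyde 1 (C2) + 2 NH3, closed last by an oxidative Weidenhagen/Debus–Radziszewski condensation.
3. Glyoxal 4 ⇒ ketol 3, ArC(=O)–CH2OH, oxidised in the flask by divalent copper.
4. Key disconnection: the C4–C5 bond of 3, between two carbonyl-derived carbons ⇒ indole-3-acyl anion (Breslow intermediate of 1 with a thiazol-2-ylidene) + formaldehyde.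

## Route

**Step 1**
Reactants: 1 6-bromo-1H-indole-3-carbaldehyde; 2 paraformaldehyde (formaldehyde source)
Product: 3 1-(6-bromo-1H-indol-3-yl)-2-hydroxyethan-1-one
Conditions: 2 (3 equiv CH2O), 3-benzyl-5-(2-hydroxyethyl)-4-methylthiazolium chloride (20 mol%), i-Pr2NEt (20 mol%), THF/DMF 4:1, 65 °C, Ar, sealed tube, 16 h
Reagents that add atoms: none
Why: Proposed new method: the thiazol-2-ylidene adds to the formyl group of 1 and proton transfer gives the Breslow enaminol (an indole-3-acyl anion equivalent), which attacks formaldehyde, the best acceptor present, and then releases the carbene to leave the aryl ketol; the closest known reaction is the carbene-catalysed cross-acyloin (hydroxymethylation) of aryl and heteroaryl aldehydes with paraformaldehyde; like 4-dimethylaminobenzaldehyde in mixed benzoin condensations, the vinylogous-formamide aldehyde 1 can act only as donor, so its homo-benzoin is shut off, and the untested point is carbene addition to the N–H free, deactivated formyl group; the step is an addition with no co-product and forms no stereocentre.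

**Step 2**
Reactants: 3 1-(6-bromo-1H-indol-3-yl)-2-hydroxyethan-1-one; 1 6-bromo-1H-indole-3-carbaldehyde
Product: 5 nortopsentin A, via indolylglyoxal 4 (not isolated)
Conditions: 1 (3 equiv), NH4OAc (15 equiv), Cu(OAc)2·H2O (2.2 equiv), AcOH, 90 °C, N2, 3 added by syringe pump over 3 h; then aq NH3 work-up
Reagents that add atoms: ammonium acetate, CC(=O)[O-].[NH4+]
Why: Weidenhagen imidazole synthesis (oxidative Debus–Radziszewski condensation): divalent copper acetate oxidises ketol 3 through its enediol to glyoxal 4, which condenses with two ammonia and the formyl carbon of 1 (this becomes C2) and aromatises by loss of water; slow addition of 3 into excess 1 keeps 4 dilute so that it does not condense with itself; no stereocentre is formed.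

## Compound list

1 | 6-bromo-1H-indole-3-carbaldehyde | O=Cc1c[nH]c2cc(Br)ccc12 | starting material
2 | paraformaldehyde (formaldehyde source) | C=O | starting material
3 | 1-(6-bromo-1H-indol-3-yl)-2-hydroxyethan-1-one | O=C(CO)c1c[nH]c2cc(Br)ccc12 | intermediate
4 | 2-(6-bromo-1H-indol-3-yl)-2-oxoacetaldehyde (indolylglyoxal) | O=CC(=O)c1c[nH]c2cc(Br)ccc12 | intermediate
5 | nortopsentin A, 2,4-bis(6-bromo-1H-indol-3-yl)-1H-imidazole | Brc1ccc2c(-c3c[nH]c(-c4c[nH]c5cc(Br)ccc45)n3)c[nH]c2c1 | target

## Step count and risks

Total step count: 2. Longest linear sequence: 2.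

The route has only two steps, so step 1 is named once and step 2 twice, for two independent ways it can fail.

**Most likely to fail: step 1.** The formyl group of 1 is a vinylogous formamide, so the carbene may not add, and formaldehyde self-condensation may then consume the C1 partner. The fallback sets out from 1 and comes back at 3. Compound 1 is N-acylated (Boc2O, cat. DMAP, MeCN) to tert-butyl 6-bromo-3-formyl-1H-indole-1-carboxylate F1, which behaves as an ordinary electron-poor aryl aldehyde because the nitrogen lone pair is tied up. The same thiazolium-catalysed addition to 2 gives tert-butyl 6-bromo-3-(2-hydroxyacetyl)-1H-indole-1-carboxylate F2. K2CO3 in MeOH at room temperature cleaves the activated N-carbamate and returns 3.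

**Second: step 2, cross- versus self-condensation.** Glyoxal 4 carries a far more electrophilic formyl group than 1 and may condense with itself to the 2-acyl-imidazole instead of with 1. The fallback sets out from 3 and comes back at 5, and never passes through a free glyoxal. Ketol 3 is converted (PPh3, CBr4, CH2Cl2/THF, 0 °C) into 2-bromo-1-(6-bromo-1H-indol-3-yl)ethan-1-one F3. Separately, 6-bromo-1H-indole-3-carbonitrile F4 (made from 1 with aq NH3 and I2 in THF; also a catalogue compound) is treated with MeAl(Cl)NH2 (from AlMe3 and NH4Cl, toluene, 80 °C) to give 6-bromo-1H-indole-3-carboximidamide F5. F3 and F5 with KHCO3 in THF/H2O at reflux give 5 by N-alkylation and cyclodehydration.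

**Third: step 2, oxidation stage.** Under ammonium acetate the ketol 3 may be aminated (leading to pyrazines) or oxidised too slowly by divalent copper. The fallback sets out from 3 and comes back at 4, taking the redox event out of the condensation. Ketol 3 is oxidised with 2-iodoxybenzoic acid (IBX, DMSO, room temperature) and isolated after aqueous work-up as 1-(6-bromo-1H-indol-3-yl)-2,2-dihydroxyethan-1-one F6, the hydrate of 4. F6 is added slowly to 1 and NH4OAc in MeOH at 40 °C, where it loses water to 4 and goes on to 5 without copper.

## Further compounds

F1 | step 1 | tert-butyl 6-bromo-3-formyl-1H-indole-1-carboxylate | CC(C)(C)OC(=O)n1cc(C=O)c2ccc(Br)cc21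
F2 | step 1 | tert-butyl 6-bromo-3-(2-hydroxyacetyl)-1H-indole-1-carboxylate | CC(C)(C)OC(=O)n1cc(C(=O)CO)c2ccc(Br)cc21
F3 | step 2 | 2-bromo-1-(6-bromo-1H-indol-3-yl)ethan-1-one | O=C(CBr)c1c[nH]c2cc(Br)ccc12
F4 | step 2 | 6-bromo-1H-indole-3-carbonitrile | N#Cc1c[nH]c2cc(Br)ccc12
F5 | step 2 | 6-bromo-1H-indole-3-carboximidamide | N=C(N)c1c[nH]c2cc(Br)ccc12
F6 | step 2 | 1-(6-bromo-1H-indol-3-yl)-2,2-dihydroxyethan-1-one | O=C(C(O)O)c1c[nH]c2cc(Br)ccc12
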